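**Retrosynthetic overview**

1. The butenolide is made last: cutting the lactone O–C16 bond and C12–C13 gives an E-alkenyl iodide (C9–CH=CH–I on the finished decalin) and buta-2,3-dienoic acid, joined by a palladium-catalysed coupling–cyclisation; the extra C11=C12 unsaturation is hydrogenated afterwards.
2. Enabling feature: the furan-2(5H)-one ring is substituted only at C13, with C14 a CH and C16 an unsubstituted OCH2. C13–C16 therefore map onto the allenic acid (central allene carbon = C13, terminal CH2 = C16, CO2H = C15), and the carboxylate can close onto a π-allyl terminus.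
3. Ring B: Diels–Alder reaction of a 2-silyloxydiene built on ring A with (E)-2-methylbut-2-enal (bonds C9–C10 and C7–C8; sets C8 and quaternary C9), Saegusa–Ito oxidation to the C5=C10 enone, CBS reduction for C6.
4. Ring A: 2-methylcyclohexane-1,3-dione, hydroxymethylated, esterified with silyl-protected phloretic acid and desymmetrised by CBS reduction (sets C4); C3 travels as a dioxolane.
5. Order of rings: ring A (purchased), ring B (step 10), butenolide ring (step 14).

Key step: step 14

Remark (numbering): halimane locants of the target are used: decalin C1–C10 (ring A: C1–C5, C10; ring B: C5–C10), side chain C11–C12, butenolide C13–C16 (C15 carbonyl, C16 the OCH2), C17 on C8, C18 (methyl) and C19 (CH2O) on C4, C20 on C9.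
Remark (abbreviation): TBS-phloretate = 3-[4-(tert-butyldimethylsilyloxy)phenyl]propanoate.
Assumption (step 4): hydride adds to the 2,2-disubstituted dione anti to the acyloxymethyl arm, as with other 2-alkyl-2-methylcyclohexane-1,3-diones, so the (S)-catalyst reduces the carbonyl group that becomes C5.
Assumption (step 10): the (R)-configured oxazaborolidinium Lewis acid exposes the face of the enal that leads to the 8S,9R series, following the usual model for 2-substituted enals.
Remark: buta-2,3-dienoic acid is a catalogue compound; it is added slowly because it oligomerises.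

**Route**

Step 1
Reactants: 1 3-(4-hydroxyphenyl)propanoic acid (phloretic acid)
Product: 3 3-[4-(tert-butyldimethylsilyloxy)phenyl]propanoic acid, via bis-silyl derivative 2 (not isolated)
Conditions: TBSCl (2.2 equiv), imidazole, DMF, rt; then AcOH–THF–H2O, rt
Reagents that add atoms: tert-butyldimethylsilyl chloride (TBSCl), CC(C)(C)[Si](C)(C)Cl
Why: Silylation of both the phenol and the acid, followed by selective hydrolysis of the far more labile silyl ester, is the standard silyl protection route to a phenol-protected acid.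

Step 2
Reactants: 4 2-methylcyclohexane-1,3-dione; 5 formaldehyde (37% aqueous)
Product: 6 2-(hydroxymethyl)-2-methylcyclohexane-1,3-dione
Conditions: aq. HCHO, Et3N (10 mol %), THF, 0 °C to rt
Reagents that add atoms: none
Why: Aldol addition (hydroxymethylation) of the acidic 2-position of the dione to formaldehyde should give the quaternary carbon, which cannot dehydrate and is not yet a stereocentre because the dione is symmetric.

Step 3
Reactants: 6 2-(hydroxymethyl)-2-methylcyclohexane-1,3-dione; 3 3-[4-(tert-butyldimethylsilyloxy)phenyl]propanoic acid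
Product: 7 (1-methyl-2,6-dioxocyclohexyl)methyl TBS-phloretate
Conditions: DCC, DMAP (5 mol %), CH2Cl2, 0 °C to rt
Reagents that add atoms: none
Why: Steglich esterification should acylate the primary alcohol under near-neutral, cold conditions that outrun retro-aldol loss of formaldehyde and avoid retro-Claisen opening of the dione.

Step 4
Reactants: 7 (1-methyl-2,6-dioxocyclohexyl)methyl TBS-phloretate
Product: 8 [(1R,2R)-2-hydroxy-1-methyl-6-oxocyclohexyl]methyl TBS-phloretate
Conditions: (S)-2-methyl-CBS-oxazaborolidine (20 mol %), BH3·SMe2 (0.6 equiv), THF, −30 °C; MeOH quench; chromatography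
Reagents that add atoms: none
Why: Corey–Bakshi–Shibata reduction should desymmetrise the dione, because the catalyst fixes the carbonyl face that receives hydride (R carbinol, erased in step 6) and the substrate's preference for attack anti to the acyloxymethyl arm then singles out one enantiotopic carbonyl group, which sets the quaternary centre (C4 of the target); the minor diastereomer, which carries the opposite quaternary configuration, is removed by chromatography.

Step 5
Reactants: 8 [(1R,2R)-2-hydroxy-1-methyl-6-oxocyclohexyl]methyl TBS-phloretate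
Product: 9 [(6R,7R)-7-hydroxy-6-methyl-1,4-dioxaspiro[4.5]decan-6-yl]methyl TBS-phloretate
Conditions: ethylene glycol, PPTS (cat.), benzene, reflux (Dean–Stark)
Reagents that add atoms: ethylene glycol, OCCO
Why: Acid-catalysed ketalisation with azeotropic removal of water should protect the only ketone present (the future C3), and the carbinol cannot eliminate into conjugation because the carbon between them is quaternary.

Step 6
Reactants: 9 [(6R,7R)-7-hydroxy-6-methyl-1,4-dioxaspiro[4.5]decan-6-yl]methyl TBS-phloretate
Product: 10 [(6R)-6-methyl-7-oxo-1,4-dioxaspiro[4.5]decan-6-yl]methyl TBS-phloretate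
Conditions: Dess–Martin periodinane, CH2Cl2, 0 °C to rt
Reagents that add atoms: none
Why: Dess–Martin oxidation should return the carbinol to the ketone (future C5) without touching ketal, ester or aryl silyl ether, so that steps 4 to 6 together amount to an enantioselective monoketalisation of the dione.

Step 7
Reactants: 10 [(6R)-6-methyl-7-oxo-1,4-dioxaspiro[4.5]decan-6-yl]methyl TBS-phloretate
Product: 11 [(6R)-6-methyl-7-(trifluoromethanesulfonyloxy)-1,4-dioxaspiro[4.5]dec-7-en-6-yl]methyl TBS-phloretate
Conditions: KN(SiMe3)2 (1.05 equiv) added to ketone and PhNTf2, THF, −78 °C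
Reagents that add atoms: N-phenylbis(trifluoromethanesulfonimide) (PhNTf2), O=S(=O)(N(c1ccccc1)S(=O)(=O)C(F)(F)F)C(F)(F)F
Why: Enol triflate formation can only occur towards the single α-methylene group (future C10) because the other α-carbon is quaternary, and the ketone is deprotonated in preference to the less acidic ester.

Step 8
Reactants: 11 [(6R)-6-methyl-7-(trifluoromethanesulfonyloxy)-1,4-dioxaspiro[4.5]dec-7-en-6-yl]methyl TBS-phloretate; 12 tributyl(1-ethoxyvinyl)stannane
Product: 14 [(6S)-7-acetyl-6-methyl-1,4-dioxaspiro[4.5]dec-7-en-6-yl]methyl TBS-phloretate, via ethoxydiene 13 (not isolated)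
Conditions: Pd(PPh3)4 (5 mol %), LiCl, THF, 65 °C; then aq. oxalic acid, THF, 0 °C
Reagents that add atoms: water, O
Why: Stille coupling of the enol triflate with the acetyl anion equivalent, followed by brief mild hydrolysis of the enol ether (much faster than that of the dioxolane), should give the enone with the ketal intact.

Step 9
Reactants: 14 [(6S)-7-acetyl-6-methyl-1,4-dioxaspiro[4.5]dec-7-en-6-yl]methyl TBS-phloretate
Product: 15 [(6S)-7-[1-(tert-butyldimethylsilyloxy)ethenyl]-6-methyl-1,4-dioxaspiro[4.5]dec-7-en-6-yl]methyl TBS-phloretate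
Conditions: KN(SiMe3)2, then TBSOTf, THF, −78 °C
Reagents that add atoms: tert-butyldimethylsilyl trifluoromethanesulfonate (TBSOTf), CC(C)(C)[Si](C)(C)OS(=O)(=O)C(F)(F)F
Why: Kinetic deprotonation of the enone at its α'-methyl group and O-silylation (silyl dienol ether formation) should give the cross-conjugated 2-silyloxydiene.

Step 10
Reactants: 15 [(6S)-7-[1-(tert-butyldimethylsilyloxy)ethenyl]-6-methyl-1,4-dioxaspiro[4.5]dec-7-en-6-yl]methyl TBS-phloretate; 16 (E)-2-methylbut-2-enal (tiglic aldehyde)
Product: 17 (4S,8S,9R) silyl enol ether aldehyde: decalin with C3 ethylene ketal, C5=C6 carrying OTBS on C6, formyl on C9, methyls on C4, C8 and C9, C19 TBS-phloretate; mixture of C10 epimers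
Conditions: (R)-o-tolyl-CBS-oxazaborolidine (20 mol %), Tf2NH (16 mol %), 16 (3 equiv), CH2Cl2, −78 to −40 °C
Reagents that add atoms: none
Why: In this catalytic enantioselective Diels–Alder reaction the 2-silyloxy group (para rule) and the ring substituent at the diene terminus (ortho rule) both direct the formyl-bearing carbon to C10, the E geometry of the enal places the C8 and C9 methyl groups cis, and the chiral Lewis acid selects the enantioface of the enal and so sets C8 and C9 whatever the diene face or endo/exo mode, which affect only the transient C10 centre.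

Step 11
Reactants: 17 (4S,8S,9R) silyl enol ether aldehyde (C10 epimers)
Product: 18 (4S,8S,9R) enone aldehyde: C6 ketone, C5=C10, formyl on C9, C3 ethylene ketal, C19 TBS-phloretate
Conditions: Pd(OAc)2 (1.1 equiv), MeCN, rt to 40 °C
Reagents that add atoms: none
Why: Saegusa–Ito oxidation of the regiodefined silyl enol ether should give the C5=C10 enone, because the divalent palladium enolate at C5 has its only β-hydrogen at C10 (C4 is quaternary), and it funnels both C10 epimers into one compound.

Step 12
Reactants: 18 (4S,8S,9R) enone aldehyde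
Product: 19 (4S,8S,9S) E-alkenyl iodide: C9–CH=CH–I, C6 ketone, C5=C10, C3 ethylene ketal, C19 TBS-phloretate
Conditions: CrCl2 (6 equiv), CHI3 (2 equiv), THF, 0 °C to rt
Reagents that add atoms: iodoform (CHI3), IC(I)I
Why: Takai olefination should convert the neopentyl aldehyde chemoselectively (enone, ester and ketal are inert to the gem-dichromium reagent) into the E-alkenyl iodide, and any Z isomer is harmless because C11=C12 is saturated in step 15.

Step 13
Reactants: 19 (4S,8S,9S) E-alkenyl iodide enone
Product: 20 (4S,6S,8S,9S) allylic alcohol: C6–OH, C5=C10, C9–CH=CH–I, C3 ethylene ketal, C19 TBS-phloretate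
Conditions: (R)-2-methyl-CBS-oxazaborolidine (0.5 equiv), BH3·SMe2, toluene, −40 °C; MeOH quench
Reagents that add atoms: none
Why: Corey–Bakshi–Shibata reduction with the (R)-catalyst should treat the tetrasubstituted alkene arm as the large group and deliver hydride to the face that gives the 6S carbinol (reagent control), while ketal, ester and alkenyl iodide are inert to borane at this temperature.

Step 14
Reactants: 20 (4S,6S,8S,9S) allylic alcohol alkenyl iodide; 21 buta-2,3-dienoic acid
Product: 23 (4S,6S,8S,9S) dienyl butenolide: 4-[(E)-2-(decalin-C9-yl)ethenyl]furan-2(5H)-one with C6–OH, C5=C10, C3 ethylene ketal, C19 TBS-phloretate, via allylpalladium iodide 22 (not isolated)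
Conditions: Pd(PPh3)4 (5 mol %), Ag2CO3 (5 mol %), K2CO3 (2 equiv), MeCN, 60 °C, slow addition of 21 (2 equiv)
Reagents that add atoms: none
Why: Oxidative addition of zerovalent palladium into the C12–I bond of 20 gives an alkenylpalladium iodide whose alkenyl group adds to the central allene carbon of 21 (carbopalladation), forming C12–C13 and a π-allylpalladium unit over C14–C13–C16 (22); the C15 carboxylate then attacks the unsubstituted terminus C16, which forms the O–C16 bond, closes the lactone and returns zerovalent palladium, while Ag2CO3 assists halide abstraction and K2CO3 takes up HI. The closest known reaction type is the palladium/silver-cocatalysed coupling–cyclisation of 2,3-allenoic acids with aryl and alkenyl halides to 4-substituted furan-2(5H)-ones. The one ring closed (O, C15, C14, C13, C16) forms by intramolecular allylic C–O substitution in an endo mode, all three allyl carbons lying inside the ring, and the cis arrangement of carboxylate and C16 that this needs is reached by π–σ–π isomerisation of the allyl unit. No stereocentre is created: the C13=C14 bond is held cis by the ring, and the geometry of C11=C12 does not matter because that bond is saturated in step 15. The step needs addition at the central allene carbon and C–O closure at C16 rather than direct cycloisomerisation of 21; the first is inherent to allene insertion, which alone gives the stabilised π-allyl unit, and the second is secured by the structure, since C16 is an unhindered CH2 four bonds from the carboxylate oxygen while C14 cannot be reached by its own carboxyl group. The free C6 hydroxyl, the ester, the dioxolane and the tetrasubstituted alkene should be spectators because 20 offers a single C–I bond to the catalyst.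

Step 15
Reactants: 23 (4S,6S,8S,9S) dienyl butenolide
Product: 24 (4S,6S,8S,9R) butenolide with saturated C11–C12: 4-[2-(decalin-C9-yl)ethyl]furan-2(5H)-one with C6–OH, C5=C10, C3 ethylene ketal, C19 TBS-phloretate
Conditions: H2 (1 atm), RhCl(PPh3)3 (10 mol %), benzene–EtOH, rt
Reagents that add atoms: none
Why: Homogeneous hydrogenation with RhCl(PPh3)3 is selective for the least substituted alkene, so the 1,2-disubstituted C11=C12 bond should be reduced while the trisubstituted conjugated butenolide alkene and the tetrasubstituted C5=C10 alkene are left.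

Step 16
Reactants: 24 (4S,6S,8S,9R) butenolide ketal
Product: 26 [(1S,5R,6S,8S)-8-hydroxy-1,5,6-trimethyl-2-oxo-5-[2-(5-oxo-2,5-dihydrofuran-3-yl)ethyl]-1,2,3,4,5,6,7,8-octahydronaphthalen-1-yl]methyl 3-(4-hydroxyphenyl)propanoate (CNP0301014.1; 4S,6S,8S,9R in halimane numbering), via silyl ether ketone 25 (not isolated)
Conditions: PPTS, THF–H2O, 45 °C; then HF·pyridine, THF, 0 °C
Reagents that add atoms: water, O
Why: Mild acid hydrolysis of the dioxolane followed by fluoride cleavage of the aryl silyl ether (global deprotection) should free the C3 ketone, which cannot pull the C5=C10 alkene into conjugation because C4 is quaternary, and the phenol, without touching any stereocentre.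

**Compound list**

1 | 3-(4-hydroxyphenyl)propanoic acid (phloretic acid) | OC(=O)CCc1ccc(O)cc1 | starting material
2 | tert-butyldimethylsilyl 3-[4-(tert-butyldimethylsilyloxy)phenyl]propanoate | CC(C)(C)[Si](C)(C)OC(=O)CCc1ccc(O[Si](C)(C)C(C)(C)C)cc1 | intermediate
3 | 3-[4-(tert-butyldimethylsilyloxy)phenyl]propanoic acid | OC(=O)CCc1ccc(O[Si](C)(C)C(C)(C)C)cc1 | intermediate
4 | 2-methylcyclohexane-1,3-dione | CC1C(=O)CCCC1=O | starting material
5 | formaldehyde (37% aqueous) | C=O | starting material
6 | 2-(hydroxymethyl)-2-methylcyclohexane-1,3-dione | CC1(CO)C(=O)CCCC1=O | intermediate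
7 | (1-methyl-2,6-dioxocyclohexyl)methyl TBS-phloretate | CC1(COC(=O)CCc2ccc(O[Si](C)(C)C(C)(C)C)cc2)C(=O)CCCC1=O | intermediate
8 | [(1R,2R)-2-hydroxy-1-methyl-6-oxocyclohexyl]methyl TBS-phloretate | O[C@@H]1CCCC(=O)[C@]1(C)COC(=O)CCc1ccc(O[Si](C)(C)C(C)(C)C)cc1 | intermediate
9 | [(6R,7R)-7-hydroxy-6-methyl-1,4-dioxaspiro[4.5]decan-6-yl]methyl TBS-phloretate | O[C@@H]1CCCC2(OCCO2)[C@]1(C)COC(=O)CCc1ccc(O[Si](C)(C)C(C)(C)C)cc1 | intermediate
10 | [(6R)-6-methyl-7-oxo-1,4-dioxaspiro[4.5]decan-6-yl]methyl TBS-phloretate | O=C1CCCC2(OCCO2)[C@]1(C)COC(=O)CCc1ccc(O[Si](C)(C)C(C)(C)C)cc1 | intermediate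
11 | [(6R)-6-methyl-7-(trifluoromethanesulfonyloxy)-1,4-dioxaspiro[4.5]dec-7-en-6-yl]methyl TBS-phloretate | O=S(=O)(OC1=CCCC2(OCCO2)[C@]1(C)COC(=O)CCc1ccc(O[Si](C)(C)C(C)(C)C)cc1)C(F)(F)F | intermediate
12 | tributyl(1-ethoxyvinyl)stannane | CCCC[Sn](CCCC)(CCCC)C(=C)OCC | starting material
13 | [(6S)-7-(1-ethoxyethenyl)-6-methyl-1,4-dioxaspiro[4.5]dec-7-en-6-yl]methyl TBS-phloretate | C=C(OCC)C1=CCCC2(OCCO2)[C@]1(C)COC(=O)CCc1ccc(O[Si](C)(C)C(C)(C)C)cc1 | intermediate
14 | [(6S)-7-acetyl-6-methyl-1,4-dioxaspiro[4.5]dec-7-en-6-yl]methyl TBS-phloretate | CC(=O)C1=CCCC2(OCCO2)[C@]1(C)COC(=O)CCc1ccc(O[Si](C)(C)C(C)(C)C)cc1 | intermediate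
15 | [(6S)-7-[1-(tert-butyldimethylsilyloxy)ethenyl]-6-methyl-1,4-dioxaspiro[4.5]dec-7-en-6-yl]methyl TBS-phloretate | C=C(O[Si](C)(C)C(C)(C)C)C1=CCCC2(OCCO2)[C@]1(C)COC(=O)CCc1ccc(O[Si](C)(C)C(C)(C)C)cc1 | intermediate
16 | (E)-2-methylbut-2-enal (tiglic aldehyde) | C/C=C(\C)C=O | starting material
17 | (4S,8S,9R) silyl enol ether aldehyde (C3 ethylene ketal, C5=C6–OTBS, C9–CHO, C19 TBS-phloretate; C10 epimers) | C[C@H]1CC(O[Si](C)(C)C(C)(C)C)=C2C(CCC3(OCCO3)[C@]2(C)COC(=O)CCc2ccc(O[Si](C)(C)C(C)(C)C)cc2)[C@]1(C)C=O | intermediate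
18 | (4S,8S,9R) enone aldehyde (C6 ketone, C5=C10, C9–CHO, C3 ethylene ketal, C19 TBS-phloretate) | C[C@H]1CC(=O)C2=C(CCC3(OCCO3)[C@]2(C)COC(=O)CCc2ccc(O[Si](C)(C)C(C)(C)C)cc2)[C@]1(C)C=O | intermediate
19 | (4S,8S,9S) E-alkenyl iodide enone (C9–CH=CH–I, C6 ketone, C5=C10, C3 ethylene ketal, C19 TBS-phloretate) | C[C@H]1CC(=O)C2=C(CCC3(OCCO3)[C@]2(C)COC(=O)CCc2ccc(O[Si](C)(C)C(C)(C)C)cc2)[C@]1(C)/C=C/I | intermediate
20 | (4S,6S,8S,9S) allylic alcohol alkenyl iodide (C6–OH, C5=C10, C9–CH=CH–I, C3 ethylene ketal, C19 TBS-phloretate) | C[C@H]1C[C@H](O)C2=C(CCC3(OCCO3)[C@]2(C)COC(=O)CCc2ccc(O[Si](C)(C)C(C)(C)C)cc2)[C@]1(C)/C=C/I | intermediate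
21 | buta-2,3-dienoic acid | C=C=CC(=O)O | starting material
22 | allylpalladium iodide from 20 and 21 (σ-allyl form at C16, phosphine ligands omitted) | C[C@H]1C[C@H](O)C2=C(CCC3(OCCO3)[C@]2(C)COC(=O)CCc2ccc(O[Si](C)(C)C(C)(C)C)cc2)[C@]1(C)/C=C/C(C[Pd]I)=CC(=O)O | intermediate
23 | (4S,6S,8S,9S) dienyl butenolide (E-C11=C12, furan-2(5H)-one at C12, C6–OH, C5=C10, C3 ethylene ketal, C19 TBS-phloretate) | C[C@H]1C[C@H](O)C2=C(CCC3(OCCO3)[C@]2(C)COC(=O)CCc2ccc(O[Si](C)(C)C(C)(C)C)cc2)[C@]1(C)/C=C/C1=CC(=O)OC1 | intermediate
24 | (4S,6S,8S,9R) butenolide with saturated C11–C12 (C6–OH, C5=C10, C3 ethylene ketal, C19 TBS-phloretate) | C[C@H]1C[C@H](O)C2=C(CCC3(OCCO3)[C@]2(C)COC(=O)CCc2ccc(O[Si](C)(C)C(C)(C)C)cc2)[C@]1(C)CCC1=CC(=O)OC1 | intermediate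
25 | (4S,6S,8S,9R) C3 ketone with the phenol still silylated | C[C@H]1C[C@H](O)C2=C(CCC(=O)[C@]2(C)COC(=O)CCc2ccc(O[Si](C)(C)C(C)(C)C)cc2)[C@]1(C)CCC1=CC(=O)OC1 | intermediate
26 | [(1S,5R,6S,8S)-8-hydroxy-1,5,6-trimethyl-2-oxo-5-[2-(5-oxo-2,5-dihydrofuran-3-yl)ethyl]-1,2,3,4,5,6,7,8-octahydronaphthalen-1-yl]methyl 3-(4-hydroxyphenyl)propanoate (CNP0301014.1) | C[C@H]1C[C@H](O)C2=C(CCC(=O)[C@]2(C)COC(=O)CCc2ccc(O)cc2)[C@]1(C)CCC1=CC(=O)OC1 | target

**Summary**

Total step count: 16. Longest linear sequence: 15 steps (steps 2 to 16, from 2-methylcyclohexane-1,3-dione); step 1 is a one-step side branch.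

Steps most likely to fail:

Step 10 (Diels–Alder). The catalyst-bound trisubstituted enal has to approach a diene whose inner carbon C5 carries the quaternary C4, so the cycloaddition may be slow or the enantioface control may erode. Fallback: setting out from 15 and 16, the cycloaddition would be run without a chiral catalyst under high pressure (about 12 kbar, CH2Cl2, rt). This should give 17 together with its 8R,9S diastereomer F1. Saegusa–Ito oxidation of the mixture as in step 11 would give 18 and the 8R,9S enone F2. These are diastereomers because C4 is fixed, so they would be separated by chromatography and the route rejoined at 18.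

Step 4 (desymmetrisation). If the intrinsic facial bias of the dione is weak, the two enantiotopic carbonyl groups are discriminated poorly and the configuration at C4 leaks. Fallback: setting out from 7, NaBH4 (0.3 equiv, MeOH, −40 °C) would give 8 as a racemate, that is, together with its enantiomer F3. Lipase-catalysed acylation (Candida antarctica lipase B, vinyl acetate, a standard kinetic resolution of secondary alcohols) should convert the R carbinol into the acetate F4, which is separated from unreacted F3. Lipase-mediated butanolysis of F4 would return 8, where the route is rejoined.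

Step 15 (chemoselective hydrogenation). The dienyl lactone may take up hydrogen slowly, and over-reduction of the butenolide alkene or alkene migration may compete. Fallback: setting out from 23, conjugate hydride delivery to C11 with [(Ph3P)CuH]6 (benzene, rt, then aqueous NH4Cl) would replace the hydrogenation. Protonation of the resulting dienolate should give 24 and, by α-protonation, the deconjugated isomer F5 with an exocyclic C12=C13 bond. DBU (CH2Cl2, rt) would then move that alkene into conjugation, which rejoins the route at 24.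

Further compounds
F1 | step 10 | 8R,9S diastereomer of 17 (C10 epimers) | C[C@@H]1CC(O[Si](C)(C)C(C)(C)C)=C2C(CCC3(OCCO3)[C@]2(C)COC(=O)CCc2ccc(O[Si](C)(C)C(C)(C)C)cc2)[C@@]1(C)C=O
F2 | step 10 | 8R,9S diastereomer of 18 | C[C@@H]1CC(=O)C2=C(CCC3(OCCO3)[C@]2(C)COC(=O)CCc2ccc(O[Si](C)(C)C(C)(C)C)cc2)[C@@]1(C)C=O
F3 | step 4 | [(1S,2S)-2-hydroxy-1-methyl-6-oxocyclohexyl]methyl TBS-phloretate (enantiomer of 8) | O[C@H]1CCCC(=O)[C@@]1(C)COC(=O)CCc1ccc(O[Si](C)(C)C(C)(C)C)cc1
F4 | step 4 | [(1R,2R)-2-acetoxy-1-methyl-6-oxocyclohexyl]methyl TBS-phloretate (acetate of 8) | CC(=O)O[C@@H]1CCCC(=O)[C@]1(C)COC(=O)CCc1ccc(O[Si](C)(C)C(C)(C)C)cc1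
F5 | step 15 | deconjugated isomer of 24 with exocyclic C12=C13 (4-alkylidene-dihydrofuran-2(3H)-one) | C[C@H]1C[C@H](O)C2=C(CCC3(OCCO3)[C@]2(C)COC(=O)CCc2ccc(O[Si](C)(C)C(C)(C)C)cc2)[C@]1(C)CC=C1CC(=O)OC1
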